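**Retrosynthetic overview**

1. Units are numbered 1–4 from the chain top. In the target, units 1, 3 and 4 are 2R,3R and unit 2 is 2S,3S; the C4–aryl bonds of units 1 and 2 are cis to O3, that of unit 3 is trans.
2. Feature: C6 of ring A of unit 4, the carbon between O5 and O7, carries C4 of unit 3. Cutting O1–C2 and C4–C4a of ring C of unit 4 leaves a 2,6-dibenzyloxy-4-hydroxyphenyl ring on unit 3 whose two carbons ortho to the hydroxyl are equivalent, so annulation with (E)-3,4-dibenzyloxycinnamaldehyde can only give the 4→6 isomer.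
3. The phenol comes from trans Friedel–Crafts arylation of the C4 cation of 8-bromo-penta-O-benzylepicatechin with the TIPS ether of 3,5-dibenzyloxyphenol. After annulation, O3 and C2 of unit 4 are set by hydroboration–oxidation, oxidation and dynamic transfer hydrogenation.
4. The two 3,4-cis interflavan bonds (unit 1 C4–unit 2 C6, then unit 2 C4–unit 3 C8) are each made by aryllithium addition to a flavan-4-one followed by Bu3SnH/CF3CO2H deoxygenation. Unit 2 comes from (+)-epicatechin, with Br at C8 as block and I at C6 as handle.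
5. Ring order: ring C of unit 4 is the only ring built (all other rings come from the two epicatechins). The unit 3–unit 4 bromide and the unit 1–unit 2 ketone are made in parallel and joined, and one hydrogenolysis removes twenty benzyl ethers and the C–Br bond.

Key step: step 9

Remark 1: (+)-epicatechin (2S,3S), 3,5-dibenzyloxyphenol and 3,4-dibenzyloxybenzaldehyde are taken as purchased materials.
Remark 2: the hand of the TsDPEN ligand in step 12 is not assigned in advance; the enantiomer that sends hydride to the Si face of C3 is to be fixed on the monomeric tetra-O-benzylflavan-3-one.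
Remark 3: the flav-3-ene and the three compounds that follow it are carried as mixtures of the two C2 epimers of unit 4.

**Route**

Step 1
Reactants: 1 (−)-epicatechin
Product: 2 5,7,3',4'-tetra-O-benzyl-(−)-epicatechin (2R,3R; 3-OH free)
Conditions: BnBr (4.4 equiv), K2CO3, DMF, 0 °C → rt
Reagents that add atoms: benzyl bromide, BrCc1ccccc1
Why: Williamson etherification of the four phenols, in which the carbonate base does not deprotonate the secondary 3-OH and no stereocentre is touched.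

Step 2
Reactants: 2 5,7,3',4'-tetra-O-benzyl-(−)-epicatechin
Product: 3 3,5,7,3',4'-penta-O-benzyl-(−)-epicatechin
Conditions: NaH, BnBr, Bu4NI (cat.), DMF, 0 °C → rt
Reagents that add atoms: benzyl bromide, BrCc1ccccc1
Why: Williamson benzylation of the secondary alkoxide, with C2 and C3 unaffected.

Step 3
Reactants: 3 3,5,7,3',4'-penta-O-benzyl-(−)-epicatechin
Product: 4 8-bromo-3,5,7,3',4'-penta-O-benzyl-(−)-epicatechin
Conditions: NBS (1.0 equiv), CH2Cl2, −78 °C → rt
Reagents that add atoms: N-bromosuccinimide, O=C1CCC(=O)N1Br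
Why: Electrophilic aromatic bromination of the trioxygenated ring A, expected at C8 because C6 lies between two benzyloxy groups and is the more hindered of the two free carbons.

Step 4
Reactants: 4 8-bromo-3,5,7,3',4'-penta-O-benzyl-(−)-epicatechin
Product: 5 8-bromo-4β-(2-ethoxyethoxy)-3,5,7,3',4'-penta-O-benzylepicatechin
Conditions: DDQ (2 equiv), 2-ethoxyethanol (5 equiv), CH2Cl2, rt
Reagents that add atoms: 2-ethoxyethanol, CCOCCO
Why: DDQ-mediated oxidative benzylic etherification (hydride abstraction from C4 to the ring A-stabilised cation, capture by the alcohol trans to the 3-benzyloxy group); the C4 configuration is planarised again in step 6.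

Step 5
Reactants: 6 3,5-dibenzyloxyphenol
Product: 7 1,3-dibenzyloxy-5-(triisopropylsilyloxy)benzene
Conditions: TIPSCl, imidazole, DMF, rt
Reagents that add atoms: chlorotriisopropylsilane, CC(C)[Si](Cl)(C(C)C)C(C)C
Why: Standard silylation of a phenol; the bulky silyl ether masks the oxygen that becomes O1 of unit 4 and screens its two neighbouring ring carbons.

Step 6
Reactants: 5 8-bromo-4β-(2-ethoxyethoxy)-penta-O-benzylepicatechin; 7 1,3-dibenzyloxy-5-(triisopropylsilyloxy)benzene
Product: 8 8-bromo-4β-[2,6-dibenzyloxy-4-(triisopropylsilyloxy)phenyl]-3,5,7,3',4'-penta-O-benzylepicatechin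
Conditions: 7 (3 equiv), Me3SiOTf (0.2 equiv), 4 Å MS, CH2Cl2, −78 → −40 °C; Et3N quench
Reagents that add atoms: none
Why: Lewis acid ionisation of the C4 ether and Friedel–Crafts arylation of the flavan-4-yl cation, the arene entering anti to the 3-benzyloxy group (4β, 3,4-trans) through its carbon between the two benzyloxy groups, since the triisopropylsilyl group shields the other two activated carbons and the C8 bromine prevents self-condensation.

Step 7
Reactants: 8 the silyl ether of step 6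
Product: 9 8-bromo-4β-(2,6-dibenzyloxy-4-hydroxyphenyl)-3,5,7,3',4'-penta-O-benzylepicatechin
Conditions: Bu4NF, AcOH, THF, 0 °C
Reagents that add atoms: none
Why: Fluoride cleavage of the aryl silyl ether, buffered with acetic acid so that the electron-rich phenoxide is not exposed to air as the free anion.

Step 8
Reactants: 10 3,4-dibenzyloxybenzaldehyde
Product: 11 (E)-3,4-dibenzyloxycinnamaldehyde
Conditions: Ph3P=CHCHO (1.1 equiv), toluene, 80 °C
Reagents that add atoms: (triphenylphosphoranylidene)acetaldehyde, O=CC=P(c1ccccc1)(c1ccccc1)c1ccccc1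
Why: Wittig olefination with a stabilised formyl ylide, which should give the E-enal.

Step 9
Reactants: 9 8-bromo-4β-(2,6-dibenzyloxy-4-hydroxyphenyl)-penta-O-benzylepicatechin; 11 (E)-3,4-dibenzyloxycinnamaldehyde
Product: 13 unit 3–unit 4 flav-3-ene (unit 3 C4 bonded to C6 of the new 2H-chromene; C2 of unit 4 as both epimers), via o-quinone methide 12 (not isolated)
Conditions: 11 (2 equiv), ethylenediammonium diacetate (0.3 equiv), 4 Å MS, toluene, 110 °C
Reagents that add atoms: none
Why: The diammonium diacetate converts enal 11 into its iminium ion, the free phenol of 9 attacks the iminium carbon through one of its two equivalent ortho carbons (C4–C4a bond), and loss of the amine gives the styryl o-quinone methide 12, whose thermal oxa-6π electrocyclisation forms O1–C2 and closes ring C as the 2H-chromene. The closest known reaction is the amine-salt-mediated condensation of resorcinols and phloroglucinol ethers with α,β-unsaturated aldehydes to 2H-chromenes. The only new stereocentre, C2 of unit 4, is not controlled here and both epimers are accepted, because step 12 resets it. The selectivity that is needed is site selectivity on the aryl ring, and the substrate fixes it: one hydroxyl is free, the other two oxygens are benzylated, and the two carbons ortho to the hydroxyl are related by symmetry, so ring A of unit 4 can only carry unit 3 at C6. Iminium activation and removal of water should favour 1,2-condensation over conjugate addition.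

Step 10
Reactants: 13 unit 3–unit 4 flav-3-ene
Product: 15 unit 3–unit 4 2,3-trans-flavan-3-ol (unit 4 3-OH free; both 2,3-trans diastereomers), via C3 alkylborane 14 (not isolated)
Conditions: BH3·THF, THF, 0 °C → rt; then NaOH aq, H2O2, 0 °C → rt
Reagents that add atoms: borane–tetrahydrofuran, B.C1CCOC1 (boron of 14 only); hydrogen peroxide, OO (oxygen on C3 of 15)
Why: Hydroboration–oxidation of a flav-3-ene, with boron going to C3 (styrene-type regiochemistry, away from the aryl-bearing C4) and syn addition anti to the C2 aryl group, so that each C2 epimer should give its 2,3-trans alcohol.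

Step 11
Reactants: 15 unit 3–unit 4 2,3-trans-flavan-3-ol
Product: 16 unit 3–unit 4 flavan-3-one (C2 of unit 4 as both epimers)
Conditions: Dess–Martin periodinane, CH2Cl2, rt
Reagents that add atoms: none
Why: Dess–Martin oxidation of the secondary alcohol to the flavan-3-one under near-neutral conditions, which removes the C3 centre and makes C2 epimerisable.

Step 12
Reactants: 16 unit 3–unit 4 flavan-3-one
Product: 17 unit 3–unit 4 2,3-cis-flavan-3-ol (unit 4 2R,3R; 3-OH free)
Conditions: RuCl(p-cymene)(TsDPEN) (5 mol%, ligand of the hand that gives 17), HCO2H–Et3N (2:3), CH2Cl2, 35 °C, Ar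
Reagents that add atoms: none
Why: Proposed new method: C2–H of the flavan-3-one is α to the ketone, benzylic and on an oxygen-bearing carbon, so the amine should interconvert the two C2 epimers through the enol faster than the ruthenium hydride reduces them, while the chiral hydride attacks the Si face of C3 of the 2R epimer (the face away from its C2 aryl group) to give the 2,3-cis 2R,3R alcohol and the 2S epimer, whose aryl group blocks that face, is drained by epimerisation; the closest known reaction type is Noyori transfer hydrogenation with dynamic kinetic resolution of α-substituted cyclic ketones such as α-substituted tetralones, chromanones and β-keto esters.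

Step 13
Reactants: 17 unit 3–unit 4 2,3-cis-flavan-3-ol
Product: 18 fully benzylated unit 3–unit 4 bromide (8-bromo-penta-O-benzylepicatechin-(4β→6)-penta-O-benzylepicatechin)
Conditions: NaH, BnBr, Bu4NI (cat.), DMF, 0 °C → rt
Reagents that add atoms: benzyl bromide, BrCc1ccccc1
Why: Williamson benzylation of the one free secondary alcohol, which the aryl bromide and the other ethers tolerate.

Step 14
Reactants: 3 3,5,7,3',4'-penta-O-benzyl-(−)-epicatechin
Product: 19 4β-hydroxy-3,5,7,3',4'-penta-O-benzylepicatechin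
Conditions: DDQ (1.5 equiv), CH2Cl2–H2O (18:1), rt
Reagents that add atoms: water, O
Why: DDQ-mediated benzylic hydroxylation at C4 (hydride abstraction, water capture anti to the 3-benzyloxy group); the new carbinol centre is removed in step 15.

Step 15
Reactants: 19 4β-hydroxy-penta-O-benzylepicatechin
Product: 20 (2R,3S)-3,5,7,3',4'-pentakis(benzyloxy)flavan-4-one (unit 1 ketone)
Conditions: Dess–Martin periodinane, CH2Cl2, rt
Reagents that add atoms: none
Why: Dess–Martin oxidation of the benzylic alcohol under non-basic conditions, so the C3 centre α to the new ketone should not epimerise.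

Step 16
Reactants: 21 (+)-epicatechin (2S,3S)
Product: 22 5,7,3',4'-tetra-O-benzyl-(+)-epicatechin
Conditions: BnBr (4.4 equiv), K2CO3, DMF, 0 °C → rt
Reagents that add atoms: benzyl bromide, BrCc1ccccc1
Why: Williamson etherification of the four phenols, as in step 1, in the enantiomeric series.

Step 17
Reactants: 22 5,7,3',4'-tetra-O-benzyl-(+)-epicatechin
Product: 23 3,5,7,3',4'-penta-O-benzyl-(+)-epicatechin
Conditions: NaH, BnBr, Bu4NI (cat.), DMF, 0 °C → rt
Reagents that add atoms: benzyl bromide, BrCc1ccccc1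
Why: Williamson benzylation of the secondary alkoxide, as in step 2.

Step 18
Reactants: 23 3,5,7,3',4'-penta-O-benzyl-(+)-epicatechin
Product: 24 8-bromo-3,5,7,3',4'-penta-O-benzyl-(+)-epicatechin
Conditions: NBS (1.0 equiv), CH2Cl2, −78 °C → rt
Reagents that add atoms: N-bromosuccinimide, O=C1CCC(=O)N1Br
Why: Electrophilic bromination at the more accessible C8, as in step 3; the bromine blocks C8 of unit 2 until the final hydrogenolysis.

Step 19
Reactants: 24 8-bromo-penta-O-benzyl-(+)-epicatechin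
Product: 25 8-bromo-6-iodo-3,5,7,3',4'-penta-O-benzyl-(+)-epicatechin
Conditions: NIS (1.1 equiv), CF3CO2H (cat.), CH2Cl2–MeCN, 0 °C → rt
Reagents that add atoms: N-iodosuccinimide, O=C1CCC(=O)N1I
Why: Electrophilic aromatic iodination at C6, the only free carbon of the trioxygenated ring A and far more nucleophilic than any carbon of the dibenzyloxyphenyl ring B.

Step 20
Reactants: 25 8-bromo-6-iodo-penta-O-benzyl-(+)-epicatechin; 20 unit 1 ketone
Product: 27 unit 1–unit 2 tertiary alcohol (C4 of unit 1 bearing OH and C6 of unit 2), via 6-lithio arene 26 (not isolated)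
Conditions: n-BuLi (1.05 equiv), THF, −78 °C; then 20, −78 → 0 °C; H2O
Reagents that add atoms: n-butyllithium, [Li]CCCC (lithium of 26 only)
Why: Iodine–lithium exchange is much faster than bromine–lithium exchange, so the C6 aryllithium forms selectively and adds 1,2 to the flavan-4-one, expected anti to the 3-benzyloxy group, although the carbinol configuration is lost in step 21.

Step 21
Reactants: 27 unit 1–unit 2 tertiary alcohol
Product: 28 unit 1–unit 2 dimer (penta-O-benzylepicatechin-(4α→6)-8-bromo-penta-O-benzyl-ent-epicatechin; unit 1 3,4-cis)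
Conditions: Bu3SnH, CF3CO2H, CH2Cl2, 0 °C
Reagents that add atoms: none
Why: Ionic deoxygenation in which the acid ionises the tertiary diaryl carbinol and the tin hydride delivers hydride to the C4 cation from the β face, anti to the 3-benzyloxy group, which should leave the aryl group α and cis to O3.

Step 22
Reactants: 28 unit 1–unit 2 dimer
Product: 29 unit 1–unit 2 dimer with a 4-hydroxyl on unit 2 (trans to its 3-benzyloxy group)
Conditions: DDQ (1.5 equiv), CH2Cl2–H2O (18:1), rt
Reagents that add atoms: water, O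
Why: DDQ benzylic hydroxylation at the only benzylic methylene of the dimer (C4 of unit 2), the diarylmethine C4–H of unit 1 being shielded by the flanking benzyloxy groups of two rings and unable to align with both of them.

Step 23
Reactants: 29 unit 1–unit 2 dimer 4-alcohol
Product: 30 unit 1–unit 2 ketone (4-oxo on unit 2)
Conditions: Dess–Martin periodinane, CH2Cl2, rt
Reagents that add atoms: none
Why: Dess–Martin oxidation of the benzylic alcohol to the flavan-4-one without base, so C3 of unit 2 should keep its configuration.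

Step 24
Reactants: 18 fully benzylated unit 3–unit 4 bromide; 30 unit 1–unit 2 ketone
Product: 32 tetrameric tertiary alcohol (C4 of unit 2 bearing OH and C8 of unit 3), via 8-lithio arene 31 (not isolated)
Conditions: t-BuLi (2.0 equiv), THF, −78 °C; then 30, −78 → 0 °C; H2O
Reagents that add atoms: tert-butyllithium, [Li]C(C)(C)C (lithium of 31 only)
Why: Bromine–lithium exchange at C8 of unit 3 (the second equivalent of the alkyllithium destroys the tert-butyl bromide before the bromine-bearing ketone is added) followed by 1,2-addition of the aryllithium to the flavan-4-one, as in step 20.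

Step 25
Reactants: 32 tetrameric tertiary alcohol
Product: 33 eicosa-O-benzyl 8-bromo (unit 2) tetramer
Conditions: Bu3SnH, CF3CO2H, CH2Cl2, 0 °C
Reagents that add atoms: none
Why: Ionic deoxygenation as in step 21, hydride entering the C4 cation of unit 2 anti to its 3-benzyloxy group (α face in this 2S,3S unit), which should place unit 3 β and cis to O3.

Step 26
Reactants: 33 eicosa-O-benzyl 8-bromo tetramer
Product: 34 CNP0120618.3
Conditions: H2 (5 bar), Pd(OH)2/C, Et3N (1.2 equiv), THF–MeOH–H2O, rt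
Reagents that add atoms: none
Why: Catalytic hydrogenolysis of the twenty benzyl ethers with concurrent hydrodebromination at C8 of unit 2, the amine taking up HBr; no stereocentre is affected.

**Compound list**

1 | (−)-epicatechin (2R,3R) | Oc1cc(O)c2c(c1)O[C@H](c1ccc(O)c(O)c1)[C@H](O)C2 | starting material
2 | 5,7,3',4'-tetra-O-benzyl-(−)-epicatechin | c9ccccc9COc1cc(OCc9ccccc9)c2c(c1)O[C@H](c4ccc(OCc9ccccc9)c(OCc9ccccc9)c4)[C@H](O)C2 | intermediate
3 | 3,5,7,3',4'-penta-O-benzyl-(−)-epicatechin | c9ccccc9COc1cc(OCc9ccccc9)c2c(c1)O[C@H](c4ccc(OCc9ccccc9)c(OCc9ccccc9)c4)[C@H](OCc9ccccc9)C2 | intermediate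
4 | 8-bromo-penta-O-benzyl-(−)-epicatechin | c9ccccc9COc1cc(OCc9ccccc9)c2c(c1Br)O[C@H](c4ccc(OCc9ccccc9)c(OCc9ccccc9)c4)[C@H](OCc9ccccc9)C2 | intermediate
5 | 8-bromo-4β-(2-ethoxyethoxy)-penta-O-benzylepicatechin | c9ccccc9COc1cc(OCc9ccccc9)c2c(c1Br)O[C@H](c4ccc(OCc9ccccc9)c(OCc9ccccc9)c4)[C@H](OCc9ccccc9)[C@H]2OCCOCC | intermediate
6 | 3,5-dibenzyloxyphenol | Oc1cc(OCc9ccccc9)cc(OCc9ccccc9)c1 | starting material
7 | 1,3-dibenzyloxy-5-(triisopropylsilyloxy)benzene | CC(C)[Si](C(C)C)(C(C)C)Oc1cc(OCc9ccccc9)cc(OCc9ccccc9)c1 | intermediate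
8 | 8-bromo-4β-[2,6-dibenzyloxy-4-(triisopropylsilyloxy)phenyl]-penta-O-benzylepicatechin | c9ccccc9COc1cc(OCc9ccccc9)c2c(c1Br)O[C@H](c4ccc(OCc9ccccc9)c(OCc9ccccc9)c4)[C@H](OCc9ccccc9)[C@H]2c1c(OCc9ccccc9)cc(O[Si](C(C)C)(C(C)C)C(C)C)cc1OCc9ccccc9 | intermediate
9 | 8-bromo-4β-(2,6-dibenzyloxy-4-hydroxyphenyl)-penta-O-benzylepicatechin | c9ccccc9COc1cc(OCc9ccccc9)c2c(c1Br)O[C@H](c4ccc(OCc9ccccc9)c(OCc9ccccc9)c4)[C@H](OCc9ccccc9)[C@H]2c1c(OCc9ccccc9)cc(O)cc1OCc9ccccc9 | intermediate
10 | 3,4-dibenzyloxybenzaldehyde | O=Cc1ccc(OCc9ccccc9)c(OCc9ccccc9)c1 | starting material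
11 | (E)-3,4-dibenzyloxycinnamaldehyde | O=C/C=C/c1ccc(OCc9ccccc9)c(OCc9ccccc9)c1 | intermediate
12 | styryl o-quinone methide on unit 3 (not isolated) | c9ccccc9COc1cc(OCc9ccccc9)c2c(c1Br)O[C@H](c4ccc(OCc9ccccc9)c(OCc9ccccc9)c4)[C@H](OCc9ccccc9)[C@H]2C1=C(OCc9ccccc9)C(=C/C=C/c4ccc(OCc9ccccc9)c(OCc9ccccc9)c4)C(=O)C=C1OCc9ccccc9 | intermediate
13 | unit 3–unit 4 flav-3-ene (C2 of unit 4 both epimers) | c9ccccc9COc1cc(OCc9ccccc9)c2c(c1Br)O[C@H](c4ccc(OCc9ccccc9)c(OCc9ccccc9)c4)[C@H](OCc9ccccc9)[C@H]2c1c(OCc9ccccc9)cc3c(c1OCc9ccccc9)C=CC(c4ccc(OCc9ccccc9)c(OCc9ccccc9)c4)O3 | intermediate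
14 | C3 alkylborane of unit 4 (2,3-trans, both C2 epimers; not isolated) | c9ccccc9COc1cc(OCc9ccccc9)c2c(c1Br)O[C@H](c4ccc(OCc9ccccc9)c(OCc9ccccc9)c4)[C@H](OCc9ccccc9)[C@H]2c1c(OCc9ccccc9)cc3c(c1OCc9ccccc9)CC(B)C(c4ccc(OCc9ccccc9)c(OCc9ccccc9)c4)O3 | intermediate
15 | unit 3–unit 4 2,3-trans-flavan-3-ol (both 2,3-trans diastereomers at unit 4) | c9ccccc9COc1cc(OCc9ccccc9)c2c(c1Br)O[C@H](c4ccc(OCc9ccccc9)c(OCc9ccccc9)c4)[C@H](OCc9ccccc9)[C@H]2c1c(OCc9ccccc9)cc3c(c1OCc9ccccc9)CC(O)C(c4ccc(OCc9ccccc9)c(OCc9ccccc9)c4)O3 | intermediate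
16 | unit 3–unit 4 flavan-3-one (C2 of unit 4 both epimers) | c9ccccc9COc1cc(OCc9ccccc9)c2c(c1Br)O[C@H](c4ccc(OCc9ccccc9)c(OCc9ccccc9)c4)[C@H](OCc9ccccc9)[C@H]2c1c(OCc9ccccc9)cc3c(c1OCc9ccccc9)CC(=O)C(c4ccc(OCc9ccccc9)c(OCc9ccccc9)c4)O3 | intermediate
17 | unit 3–unit 4 2,3-cis-flavan-3-ol (unit 4 2R,3R) | c9ccccc9COc1cc(OCc9ccccc9)c2c(c1Br)O[C@H](c4ccc(OCc9ccccc9)c(OCc9ccccc9)c4)[C@H](OCc9ccccc9)[C@H]2c1c(OCc9ccccc9)cc3c(c1OCc9ccccc9)C[C@@H](O)[C@@H](c4ccc(OCc9ccccc9)c(OCc9ccccc9)c4)O3 | intermediate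
18 | 8-bromo-penta-O-benzylepicatechin-(4β→6)-penta-O-benzylepicatechin | c9ccccc9COc1cc(OCc9ccccc9)c2c(c1Br)O[C@H](c4ccc(OCc9ccccc9)c(OCc9ccccc9)c4)[C@H](OCc9ccccc9)[C@H]2c1c(OCc9ccccc9)cc3c(c1OCc9ccccc9)C[C@@H](OCc9ccccc9)[C@@H](c4ccc(OCc9ccccc9)c(OCc9ccccc9)c4)O3 | intermediate
19 | 4β-hydroxy-penta-O-benzylepicatechin | c9ccccc9COc1cc(OCc9ccccc9)c2c(c1)O[C@H](c4ccc(OCc9ccccc9)c(OCc9ccccc9)c4)[C@H](OCc9ccccc9)[C@H]2O | intermediate
20 | (2R,3S)-3,5,7,3',4'-pentakis(benzyloxy)flavan-4-one | c9ccccc9COc1cc(OCc9ccccc9)c2c(c1)O[C@H](c4ccc(OCc9ccccc9)c(OCc9ccccc9)c4)[C@H](OCc9ccccc9)C2=O | intermediate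
21 | (+)-epicatechin (2S,3S) | Oc1cc(O)c2c(c1)O[C@@H](c1ccc(O)c(O)c1)[C@@H](O)C2 | starting material
22 | 5,7,3',4'-tetra-O-benzyl-(+)-epicatechin | c9ccccc9COc1cc(OCc9ccccc9)c2c(c1)O[C@@H](c4ccc(OCc9ccccc9)c(OCc9ccccc9)c4)[C@@H](O)C2 | intermediate
23 | 3,5,7,3',4'-penta-O-benzyl-(+)-epicatechin | c9ccccc9COc1cc(OCc9ccccc9)c2c(c1)O[C@@H](c4ccc(OCc9ccccc9)c(OCc9ccccc9)c4)[C@@H](OCc9ccccc9)C2 | intermediate
24 | 8-bromo-penta-O-benzyl-(+)-epicatechin | c9ccccc9COc1cc(OCc9ccccc9)c2c(c1Br)O[C@@H](c4ccc(OCc9ccccc9)c(OCc9ccccc9)c4)[C@@H](OCc9ccccc9)C2 | intermediate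
25 | 8-bromo-6-iodo-penta-O-benzyl-(+)-epicatechin | c9ccccc9COc1c(I)c(OCc9ccccc9)c2c(c1Br)O[C@@H](c4ccc(OCc9ccccc9)c(OCc9ccccc9)c4)[C@@H](OCc9ccccc9)C2 | intermediate
26 | 8-bromo-6-lithio-penta-O-benzyl-(+)-epicatechin (not isolated) | c9ccccc9COc1c([Li])c(OCc9ccccc9)c2c(c1Br)O[C@@H](c4ccc(OCc9ccccc9)c(OCc9ccccc9)c4)[C@@H](OCc9ccccc9)C2 | intermediate
27 | unit 1–unit 2 tertiary alcohol (aryl drawn anti to O3 of unit 1; configuration immaterial) | c9ccccc9COc1cc(OCc9ccccc9)c2c(c1)O[C@H](c4ccc(OCc9ccccc9)c(OCc9ccccc9)c4)[C@H](OCc9ccccc9)[C@@]2(O)c1c(OCc9ccccc9)c(Br)c2c(c1OCc9ccccc9)C[C@H](OCc9ccccc9)[C@H](c4ccc(OCc9ccccc9)c(OCc9ccccc9)c4)O2 | intermediate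
28 | penta-O-benzylepicatechin-(4α→6)-8-bromo-penta-O-benzyl-ent-epicatechin | c9ccccc9COc1cc(OCc9ccccc9)c2c(c1)O[C@H](c4ccc(OCc9ccccc9)c(OCc9ccccc9)c4)[C@H](OCc9ccccc9)[C@@H]2c1c(OCc9ccccc9)c(Br)c2c(c1OCc9ccccc9)C[C@H](OCc9ccccc9)[C@H](c4ccc(OCc9ccccc9)c(OCc9ccccc9)c4)O2 | intermediate
29 | unit 1–unit 2 dimer with 4-hydroxyl on unit 2 (trans to its 3-benzyloxy group) | c9ccccc9COc1cc(OCc9ccccc9)c2c(c1)O[C@H](c4ccc(OCc9ccccc9)c(OCc9ccccc9)c4)[C@H](OCc9ccccc9)[C@@H]2c1c(OCc9ccccc9)c(Br)c2c(c1OCc9ccccc9)[C@@H](O)[C@H](OCc9ccccc9)[C@H](c4ccc(OCc9ccccc9)c(OCc9ccccc9)c4)O2 | intermediate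
30 | unit 1–unit 2 ketone (4-oxo on unit 2) | c9ccccc9COc1cc(OCc9ccccc9)c2c(c1)O[C@H](c4ccc(OCc9ccccc9)c(OCc9ccccc9)c4)[C@H](OCc9ccccc9)[C@@H]2c1c(OCc9ccccc9)c(Br)c2c(c1OCc9ccccc9)C(=O)[C@H](OCc9ccccc9)[C@H](c4ccc(OCc9ccccc9)c(OCc9ccccc9)c4)O2 | intermediate
31 | 8-lithio unit 3–unit 4 arene (not isolated) | c9ccccc9COc1cc(OCc9ccccc9)c2c(c1[Li])O[C@H](c4ccc(OCc9ccccc9)c(OCc9ccccc9)c4)[C@H](OCc9ccccc9)[C@H]2c1c(OCc9ccccc9)cc3c(c1OCc9ccccc9)C[C@@H](OCc9ccccc9)[C@@H](c4ccc(OCc9ccccc9)c(OCc9ccccc9)c4)O3 | intermediate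
32 | tetrameric tertiary alcohol (unit 3 drawn anti to O3 of unit 2; configuration immaterial) | c9ccccc9COc1cc(OCc9ccccc9)c2c(c1)O[C@H](c4ccc(OCc9ccccc9)c(OCc9ccccc9)c4)[C@H](OCc9ccccc9)[C@@H]2c1c(OCc9ccccc9)c(Br)c2c(c1OCc9ccccc9)[C@@](O)(c1c(OCc9ccccc9)cc(OCc9ccccc9)c3c1O[C@H](c4ccc(OCc9ccccc9)c(OCc9ccccc9)c4)[C@H](OCc9ccccc9)[C@H]3c1c(OCc9ccccc9)cc3c(c1OCc9ccccc9)C[C@@H](OCc9ccccc9)[C@@H](c4ccc(OCc9ccccc9)c(OCc9ccccc9)c4)O3)[C@H](OCc9ccccc9)[C@H](c4ccc(OCc9ccccc9)c(OCc9ccccc9)c4)O2 | intermediate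
33 | eicosa-O-benzyl 8-bromo (unit 2) tetramer | c9ccccc9COc1cc(OCc9ccccc9)c2c(c1)O[C@H](c4ccc(OCc9ccccc9)c(OCc9ccccc9)c4)[C@H](OCc9ccccc9)[C@@H]2c1c(OCc9ccccc9)c(Br)c2c(c1OCc9ccccc9)[C@H](c1c(OCc9ccccc9)cc(OCc9ccccc9)c3c1O[C@H](c4ccc(OCc9ccccc9)c(OCc9ccccc9)c4)[C@H](OCc9ccccc9)[C@H]3c1c(OCc9ccccc9)cc3c(c1OCc9ccccc9)C[C@@H](OCc9ccccc9)[C@@H](c4ccc(OCc9ccccc9)c(OCc9ccccc9)c4)O3)[C@H](OCc9ccccc9)[C@H](c4ccc(OCc9ccccc9)c(OCc9ccccc9)c4)O2 | intermediate
34 | CNP0120618.3 | Oc1cc(O)c2c(c1)O[C@H](c1ccc(O)c(O)c1)[C@H](O)[C@@H]2c1c(O)cc2c(c1O)[C@H](c1c(O)cc(O)c3c1O[C@H](c1ccc(O)c(O)c1)[C@H](O)[C@H]3c1c(O)cc3c(c1O)C[C@@H](O)[C@@H](c1ccc(O)c(O)c1)O3)[C@H](O)[C@H](c1ccc(O)c(O)c1)O2 | target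

**Step count and risks**

Total step count: 26. Longest linear sequence: 14 steps (steps 1–4, 6, 7, 9–13, 24–26).

Steps most likely to fail:

1. Step 12 (labelled step). Epimerisation at C2 of the unit 4 ketone may be slower than hydride transfer, or the catalyst may discriminate poorly between the faces of a ketone that has no aryl group on the carbonyl carbon, so that the reduction does not converge on one alcohol. Fallback with known chemistry, setting out from 16 and returning at 17: ketone 16 is reduced with LiBH(s-Bu)3 in THF at −78 °C, the established substrate-controlled way from flavan-3-ones to 2,3-cis-flavan-3-ols (hydride anti to the C2 aryl group). This should give 17 together with its unit 4 epimer, the (2S,3S) cis alcohol F1. The two are diastereomers through the fixed centres of unit 3 and are to be separated on silica. F1 is oxidised back to 16 with Dess–Martin periodinane, 16 is equilibrated at C2 with DBU in CH2Cl2 and reduced again, so that material is funnelled to 17.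

2. Step 9. Conjugate addition of the ring carbon to the iminium ion (leading to 4-aryl chroman products) may compete with 1,2-condensation, or the condensation may stall at an ortho carbon crowded by the neighbouring benzyloxy group. Fallback setting out from 9 and 10 and returning at 13: phenol 9 is ortho-formylated (MgCl2, Et3N, paraformaldehyde, MeCN, reflux) at either of its equivalent ortho carbons to the salicylaldehyde F2. Aldehyde 10 is converted with dimethyl (1-diazo-2-oxopropyl)phosphonate, K2CO3 and MeOH into 4-ethynyl-1,2-dibenzyloxybenzene F3, and by catecholborane hydroboration and hydrolysis into (E)-2-(3,4-dibenzyloxyphenyl)vinylboronic acid F4. F2, F4 and dibenzylamine (0.4 equiv, dioxane, 90 °C) should then give 13 by a Petasis borono-Mannich reaction, loss of the amine to the same o-quinone methide 12 and 6π closure. The carbon skeleton is fixed before ring closure, so a 1,4-pathway cannot arise.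

3. Step 6. Attack through a ring carbon next to the silyloxy group (loss of site selectivity on arene 7), or loss of the silyl group under the Lewis acid, would give regioisomeric aryl adducts. Fallback setting out from 5 and returning at 8: 5 is coupled with excess phloroglucinol (BF3·OEt2, THF–CH2Cl2, 0 °C). Its three ring carbons are equivalent, so a single 4β adduct, the 2,4,6-trihydroxyphenyl compound F5, is expected. The hydroxyl para to the flavanyl group, the only unhindered one, is silylated with TIPSCl (1 equiv) and imidazole in DMF at 0 °C to the mono-silyl ether F6. The two flanking hydroxyls are then benzylated (BnBr, K2CO3, acetone, reflux) to give 8.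

**Further compounds**

F1 | step 12 | unit 3–unit 4 2,3-cis-flavan-3-ol with unit 4 2S,3S | c9ccccc9COc1cc(OCc9ccccc9)c2c(c1Br)O[C@H](c4ccc(OCc9ccccc9)c(OCc9ccccc9)c4)[C@H](OCc9ccccc9)[C@H]2c1c(OCc9ccccc9)cc3c(c1OCc9ccccc9)C[C@H](O)[C@H](c4ccc(OCc9ccccc9)c(OCc9ccccc9)c4)O3
F2 | step 9 | 8-bromo-4β-(2,6-dibenzyloxy-3-formyl-4-hydroxyphenyl)-penta-O-benzylepicatechin | c9ccccc9COc1cc(OCc9ccccc9)c2c(c1Br)O[C@H](c4ccc(OCc9ccccc9)c(OCc9ccccc9)c4)[C@H](OCc9ccccc9)[C@H]2c1c(OCc9ccccc9)cc(O)c(C=O)c1OCc9ccccc9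
F3 | step 9 | 4-ethynyl-1,2-dibenzyloxybenzene | C#Cc1ccc(OCc9ccccc9)c(OCc9ccccc9)c1
F4 | step 9 | (E)-2-(3,4-dibenzyloxyphenyl)vinylboronic acid | OB(O)/C=C/c1ccc(OCc9ccccc9)c(OCc9ccccc9)c1
F5 | step 6 | 8-bromo-4β-(2,4,6-trihydroxyphenyl)-penta-O-benzylepicatechin | c9ccccc9COc1cc(OCc9ccccc9)c2c(c1Br)O[C@H](c4ccc(OCc9ccccc9)c(OCc9ccccc9)c4)[C@H](OCc9ccccc9)[C@H]2c1c(O)cc(O)cc1O
F6 | step 6 | 8-bromo-4β-[2,6-dihydroxy-4-(triisopropylsilyloxy)phenyl]-penta-O-benzylepicatechin | c9ccccc9COc1cc(OCc9ccccc9)c2c(c1Br)O[C@H](c4ccc(OCc9ccccc9)c(OCc9ccccc9)c4)[C@H](OCc9ccccc9)[C@H]2c1c(O)cc(O[Si](C(C)C)(C(C)C)C(C)C)cc1O
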